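**Retrosynthetic overview**
1. The target comes from C15 desilylation of the (1S)-carbinol, which is set by CBS reduction of a macrocyclic C1 enone.
2. The ten-membered ring (second and last ring) is closed at C1–C10 by a Nozaki–Hiyama–Kishi reaction of a C1 aldehyde with a (Z)-alkenyl iodide.
3. The C8 (S)-2-methylbutanoate is installed by Mitsunobu inversion of the 8-epi carbinol that the coupling delivers.
4. Key C7–C8 bond: intermolecular zinc Barbier carbonyl allylation of (Z)-3-iodobut-2-enal with a (5R)-3-(bromomethyl)butenolide; C6 controls C7 (trans lactone) and C8.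
5. The butenolide (first ring) comes from RCM of a 2-(bromomethyl)acrylate of a lipase-resolved dienol; the C4=C5 olefin comes from NaAlH2(OCH2CH2OCH3)2/I2 hydroalumination–iodination and B-alkyl Suzuki coupling.

Assumption: atom labels C1–C15 in the explanations follow germacrane numbering of the target (C6 = lactone O–CH, C8 = ester O–CH, C1 = secondary carbinol, C15 = CH2OH carbon).

**Step 1**
Reactants: 1 prop-2-yn-1-ol
Product: 2 tert-butyl(diphenyl)(prop-2-yn-1-yloxy)silane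
Conditions: TBDPSCl, imidazole, CH2Cl2, 0 °C to rt
Reagents that add atoms: tert-butyl(chloro)diphenylsilane (TBDPSCl), CC(C)(C)[Si](Cl)(c1ccccc1)c1ccccc1
Why: Routine silylation of a primary alcohol gives a robust TBDPS ether that masks the future C15–OH until the last step.

**Step 2**
Reactants: 2 tert-butyl(diphenyl)(prop-2-yn-1-yloxy)silane, 3 prop-2-enal (acrolein)
Product: 5 rac-6-[(tert-butyldiphenylsilyl)oxy]hex-1-en-4-yn-3-ol, via lithium acetylide 4 (not isolated)
Conditions: n-BuLi, THF, −78 °C; then 3, −78 °C; H2O quench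
Reagents that add atoms: none
Why: Acetylide 1,2-addition to the enal gives the vinyl propargyl carbinol (future C6) as a racemate.

**Step 3**
Reactants: 5 rac-6-[(tert-butyldiphenylsilyl)oxy]hex-1-en-4-yn-3-ol
Product: 6 (3S)-6-[(tert-butyldiphenylsilyl)oxy]hex-1-en-4-yn-3-ol
Conditions: Novozym 435 (immobilised Candida antarctica lipase B), vinyl acetate, hexane, 30 °C, to about 55% conversion; chromatography
Reagents that add atoms: none
Why: Lipase kinetic resolution following Kazlauskas' rule (small vinyl, long alkynyl arm) acetylates the (R)-alcohol and leaves the (S)-alcohol, which fixes C6.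

**Step 4**
Reactants: 6 (3S)-6-[(tert-butyldiphenylsilyl)oxy]hex-1-en-4-yn-3-ol
Product: 8 (3S,4Z)-6-[(tert-butyldiphenylsilyl)oxy]-5-iodohexa-1,4-dien-3-ol, via sodium alkenylalanate 7 (not isolated)
Conditions: NaAlH2(OCH2CH2OCH3)2 (1.6 equiv), THF, 0 °C to rt; then I2, THF, −78 to 0 °C; aq Na2S2O3
Reagents that add atoms: iodine, II
Why: Alkoxide-directed trans-hydroalumination puts hydride on C5 and aluminium on C4 in a five-membered oxaaluminacycle, and iodinolysis with retention gives the alkenyl iodide with iodine cis to C6.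

**Step 5**
Reactants: 8 (3S,4Z)-6-[(tert-butyldiphenylsilyl)oxy]-5-iodohexa-1,4-dien-3-ol, 9 tert-butyl(dimethyl)(prop-2-en-1-yloxy)silane
Product: 11 (3S,4E)-8-[(tert-butyldimethylsilyl)oxy]-5-{[(tert-butyldiphenylsilyl)oxy]methyl}octa-1,4-dien-3-ol, via B-alkyl-9-BBN borane 10 (not isolated)
Conditions: 9, 9-BBN-H, THF, 0 °C to rt; then 8, Pd(dppf)Cl2 (5 mol %), AsPh3, Cs2CO3, DMF/H2O, rt
Reagents that add atoms: none
Why: B-alkyl Suzuki–Miyaura coupling (anti-Markovnikov hydroboration, then sp3–sp2 coupling with retention) places the C3–C1 chain cis to C6; the descriptor changes to E only through CIP priorities.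

**Step 6**
Reactants: 11 (3S,4E)-8-[(tert-butyldimethylsilyl)oxy]-5-{[(tert-butyldiphenylsilyl)oxy]methyl}octa-1,4-dien-3-ol, 12 2-(bromomethyl)prop-2-enoic acid
Product: 13 (3S,4E)-8-[(tert-butyldimethylsilyl)oxy]-5-{[(tert-butyldiphenylsilyl)oxy]methyl}octa-1,4-dien-3-yl 2-(bromomethyl)prop-2-enoate
Conditions: DIC, DMAP (5 mol %), CH2Cl2, 0 °C
Reagents that add atoms: none
Why: Carbodiimide (Steglich-type) esterification at low temperature acylates the secondary alcohol without touching the C6 stereocentre or displacing the allylic bromide.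

**Step 7**
Reactants: 13 (3S,4E)-8-[(tert-butyldimethylsilyl)oxy]-5-{[(tert-butyldiphenylsilyl)oxy]methyl}octa-1,4-dien-3-yl 2-(bromomethyl)prop-2-enoate
Product: 14 (5R)-3-(bromomethyl)-5-[(1E)-5-[(tert-butyldimethylsilyl)oxy]-2-{[(tert-butyldiphenylsilyl)oxy]methyl}pent-1-en-1-yl]furan-2(5H)-one
Conditions: second-generation Grubbs catalyst RuCl2(H2IMes)(PCy3)(=CHPh) (5 mol %), CH2Cl2 (0.01 M), 40 °C
Reagents that add atoms: none
Why: Ring-closing metathesis starts at the terminal vinyl group and closes onto the acrylate to give the five-membered butenolide (C7=C11), while the trisubstituted C4=C5 olefin is too hindered to compete.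

**Step 8**
Reactants: 15 but-2-yn-1-ol
Product: 17 (2Z)-3-iodobut-2-en-1-ol, via sodium alkenylalanate 16 (not isolated)
Conditions: NaAlH2(OCH2CH2OCH3)2, THF, 0 °C to rt; then I2, THF, −78 to 0 °C; aq Na2S2O3
Reagents that add atoms: iodine, II
Why: The same directed trans-hydroalumination–iodination gives the Z alkenyl iodide (iodine cis to CH2OH) that becomes the C9=C10 olefin.

**Step 9**
Reactants: 17 (2Z)-3-iodobut-2-en-1-ol
Product: 18 (2Z)-3-iodobut-2-enal
Conditions: MnO2 (activated, excess), CH2Cl2, rt, dark; used at once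
Reagents that add atoms: none
Why: Neutral allylic oxidation gives the enal without Z/E isomerisation or loss of iodide.

**Step 10**
Reactants: 14 (5R)-3-(bromomethyl)-5-[(1E)-5-[(tert-butyldimethylsilyl)oxy]-2-{[(tert-butyldiphenylsilyl)oxy]methyl}pent-1-en-1-yl]furan-2(5H)-one, 18 (2Z)-3-iodobut-2-enal
Product: 20 (4R,5R)-5-[(1E)-5-[(tert-butyldimethylsilyl)oxy]-2-{[(tert-butyldiphenylsilyl)oxy]methyl}pent-1-en-1-yl]-4-[(1R,2Z)-1-hydroxy-3-iodobut-2-en-1-yl]-3-methylidenedihydrofuran-2(3H)-one, via allylzinc bromide 19 (not isolated)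
Conditions: Zn dust, THF/sat. aq NH4Cl (3:1), 0 °C to rt
Reagents that add atoms: none
Why: In this Barbier carbonyl allylation the allylzinc adds through C7 in a chair Zimmerman–Traxler transition state on the ring face anti to the C6 side chain, which gives the trans lactone and the 7,8-anti carbinol (C8 epimeric to the target), while the alkenyl iodide is inert to zinc.

**Step 11**
Reactants: 20 (4R,5R)-5-[(1E)-5-[(tert-butyldimethylsilyl)oxy]-2-{[(tert-butyldiphenylsilyl)oxy]methyl}pent-1-en-1-yl]-4-[(1R,2Z)-1-hydroxy-3-iodobut-2-en-1-yl]-3-methylidenedihydrofuran-2(3H)-one, 21 (2S)-2-methylbutanoic acid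
Product: 22 (1S,2Z)-1-[(2R,3S)-2-[(1E)-5-[(tert-butyldimethylsilyl)oxy]-2-{[(tert-butyldiphenylsilyl)oxy]methyl}pent-1-en-1-yl]-4-methylidene-5-oxotetrahydrofuran-3-yl]-3-iodobut-2-en-1-yl (2S)-2-methylbutanoate
Conditions: PPh3, DIAD, toluene, 0 °C to rt
Reagents that add atoms: none
Why: Mitsunobu esterification displaces the activated C8 oxygen by SN2 with clean inversion, which corrects C8 to the target configuration and installs the (S)-2-methylbutanoate in one operation.

**Step 12**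
Reactants: 22 (the C8 ester with TBS and TBDPS ethers)
Product: 23 (1S,2Z)-1-[(2R,3S)-2-[(1E)-2-{[(tert-butyldiphenylsilyl)oxy]methyl}-5-hydroxypent-1-en-1-yl]-4-methylidene-5-oxotetrahydrofuran-3-yl]-3-iodobut-2-en-1-yl (2S)-2-methylbutanoate
Conditions: PPTS (cat.), MeOH, rt
Reagents that add atoms: none
Why: Mild acidic methanolysis cleaves the primary TBS ether far faster than the TBDPS ether and leaves the lactone, the ester and the alkenyl iodide untouched.

**Step 13**
Reactants: 23 (the C1 primary alcohol)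
Product: 24 (1S,2Z)-1-[(2R,3S)-2-[(1E)-2-{[(tert-butyldiphenylsilyl)oxy]methyl}-5-oxopent-1-en-1-yl]-4-methylidene-5-oxotetrahydrofuran-3-yl]-3-iodobut-2-en-1-yl (2S)-2-methylbutanoate
Conditions: Dess–Martin periodinane, CH2Cl2, 0 °C to rt
Reagents that add atoms: none
Why: Dess–Martin oxidation gives the C1 aldehyde under neutral conditions with no epimerisable centre adjacent to it.

**Step 14**
Reactants: 24 (the C1 aldehyde / C10 alkenyl iodide)
Product: 26 (3aR,4R,5Z,7RS,10E,11aR)-10-{[(tert-butyldiphenylsilyl)oxy]methyl}-7-hydroxy-6-methyl-3-methylidene-2-oxo-2,3,3a,4,7,8,9,11a-octahydrocyclodeca[b]furan-4-yl (2S)-2-methylbutanoate, via alkenylchromium dichloride 25 (not isolated)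
Conditions: CrCl2 (10 equiv), NiCl2 (0.1 equiv), degassed DMSO/THF (3:1), 0.003 M, slow addition, rt
Reagents that add atoms: none
Why: In this Nozaki–Hiyama–Kishi macrocyclisation the alkenylchromium adds only to the aldehyde with retention of the Z geometry and closes the low-strain cis,cis-cyclodeca-1,6-diene ring, leaving C1 as an epimer mixture that is converged in the next two steps.

**Step 15**
Reactants: 26 (the macrocyclic C1 carbinol, epimer mixture)
Product: 27 (3aR,4R,5Z,10E,11aR)-10-{[(tert-butyldiphenylsilyl)oxy]methyl}-6-methyl-3-methylidene-2,7-dioxo-2,3,3a,4,7,8,9,11a-octahydrocyclodeca[b]furan-4-yl (2S)-2-methylbutanoate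
Conditions: Dess–Martin periodinane, CH2Cl2, 0 °C to rt
Reagents that add atoms: none
Why: Oxidation of both allylic alcohol epimers converges them to a single Z enone.

**Step 16**
Reactants: 27 (the macrocyclic C1 enone)
Product: 28 (3aR,4R,5Z,7S,10E,11aR)-10-{[(tert-butyldiphenylsilyl)oxy]methyl}-7-hydroxy-6-methyl-3-methylidene-2-oxo-2,3,3a,4,7,8,9,11a-octahydrocyclodeca[b]furan-4-yl (2S)-2-methylbutanoate
Conditions: (R)-2-methyl-CBS-oxazaborolidine (1.0 equiv), catecholborane, toluene, −78 °C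
Reagents that add atoms: none
Why: In this Corey–Bakshi–Shibata reduction the (R)-oxazaborolidine treats the α-methyl alkenyl arm (C10) as the large group and delivers hydride to give the (1S)-carbinol under reagent control, and catecholborane at −78 °C spares the α-methylene lactone.

**Step 17**
Reactants: 28 (the TBDPS-protected (1S)-carbinol)
Product: 29 (3aR,4R,5Z,7S,10E,11aR)-7-hydroxy-10-(hydroxymethyl)-6-methyl-3-methylidene-2-oxo-2,3,3a,4,7,8,9,11a-octahydrocyclodeca[b]furan-4-yl (2S)-2-methylbutanoate (CNP0526758.1)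
Conditions: HF·pyridine, pyridine, THF, 0 °C to rt
Reagents that add atoms: none
Why: Buffered fluoride desilylation removes the TBDPS ether without base, so the α-methylene lactone, the ester and both Z ring olefins survive.

**Compound list**
1 | prop-2-yn-1-ol | C#CCO | starting material
2 | tert-butyl(diphenyl)(prop-2-yn-1-yloxy)silane | C#CCO[Si](c1ccccc1)(c1ccccc1)C(C)(C)C | intermediate
3 | prop-2-enal (acrolein) | C=CC=O | starting material
4 | lithium acetylide of 2 | [Li]C#CCO[Si](c1ccccc1)(c1ccccc1)C(C)(C)C | intermediate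
5 | rac-6-[(tert-butyldiphenylsilyl)oxy]hex-1-en-4-yn-3-ol | C=CC(O)C#CCO[Si](c1ccccc1)(c1ccccc1)C(C)(C)C | intermediate
6 | (3S)-6-[(tert-butyldiphenylsilyl)oxy]hex-1-en-4-yn-3-ol | C=C[C@H](O)C#CCO[Si](c1ccccc1)(c1ccccc1)C(C)(C)C | intermediate
7 | sodium cyclic alkenylalanate from 6 (five-membered oxaaluminacycle, Al on C4) | C=C[C@@H]1O[Al-](OCCOC)(OCCOC)C(CO[Si](c2ccccc2)(c2ccccc2)C(C)(C)C)=C1.[Na+] | intermediate
8 | (3S,4Z)-6-[(tert-butyldiphenylsilyl)oxy]-5-iodohexa-1,4-dien-3-ol | C=C[C@H](O)/C=C(\I)CO[Si](c1ccccc1)(c1ccccc1)C(C)(C)C | intermediate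
9 | tert-butyl(dimethyl)(prop-2-en-1-yloxy)silane (allyl TBS ether) | C=CCO[Si](C)(C)C(C)(C)C | starting material
10 | 9-{3-[(tert-butyldimethylsilyl)oxy]propyl}-9-borabicyclo[3.3.1]nonane | CC(C)(C)[Si](C)(C)OCCCB1C2CCCC1CCC2 | intermediate
11 | (3S,4E)-8-[(tert-butyldimethylsilyl)oxy]-5-{[(tert-butyldiphenylsilyl)oxy]methyl}octa-1,4-dien-3-ol | C=C[C@H](O)/C=C(\CCCO[Si](C)(C)C(C)(C)C)CO[Si](c1ccccc1)(c1ccccc1)C(C)(C)C | intermediate
12 | 2-(bromomethyl)prop-2-enoic acid | C=C(CBr)C(=O)O | starting material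
13 | (3S,4E)-8-[(tert-butyldimethylsilyl)oxy]-5-{[(tert-butyldiphenylsilyl)oxy]methyl}octa-1,4-dien-3-yl 2-(bromomethyl)prop-2-enoate | C=C[C@H](OC(=O)C(=C)CBr)/C=C(\CCCO[Si](C)(C)C(C)(C)C)CO[Si](c1ccccc1)(c1ccccc1)C(C)(C)C | intermediate
14 | (5R)-3-(bromomethyl)-5-[(1E)-5-[(tert-butyldimethylsilyl)oxy]-2-{[(tert-butyldiphenylsilyl)oxy]methyl}pent-1-en-1-yl]furan-2(5H)-one | BrCC1=C[C@@H](/C=C(\CCCO[Si](C)(C)C(C)(C)C)CO[Si](c2ccccc2)(c2ccccc2)C(C)(C)C)OC1=O | intermediate
15 | but-2-yn-1-ol | CC#CCO | starting material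
16 | sodium cyclic alkenylalanate from 15 | CC1=CCO[Al-]1(OCCOC)OCCOC.[Na+] | intermediate
17 | (2Z)-3-iodobut-2-en-1-ol | C/C(I)=C/CO | intermediate
18 | (2Z)-3-iodobut-2-enal | C/C(I)=C/C=O | intermediate
19 | allylzinc bromide from 14 | Br[Zn]CC1=C[C@@H](/C=C(\CCCO[Si](C)(C)C(C)(C)C)CO[Si](c2ccccc2)(c2ccccc2)C(C)(C)C)OC1=O | intermediate
20 | (4R,5R)-5-[(1E)-5-[(tert-butyldimethylsilyl)oxy]-2-{[(tert-butyldiphenylsilyl)oxy]methyl}pent-1-en-1-yl]-4-[(1R,2Z)-1-hydroxy-3-iodobut-2-en-1-yl]-3-methylidenedihydrofuran-2(3H)-one (trans lactone, C8 epimeric to target) | C=C1C(=O)O[C@H](/C=C(/CO[Si](c2ccccc2)(c2ccccc2)C(C)(C)C)CCCO[Si](C)(C)C(C)(C)C)[C@H]1[C@@H](O)/C=C(/C)I | intermediate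
21 | (2S)-2-methylbutanoic acid | CC[C@H](C)C(=O)O | starting material
22 | (1S,2Z)-1-[(2R,3S)-2-[(1E)-5-[(tert-butyldimethylsilyl)oxy]-2-{[(tert-butyldiphenylsilyl)oxy]methyl}pent-1-en-1-yl]-4-methylidene-5-oxotetrahydrofuran-3-yl]-3-iodobut-2-en-1-yl (2S)-2-methylbutanoate | C=C1C(=O)O[C@H](/C=C(/CO[Si](c2ccccc2)(c2ccccc2)C(C)(C)C)CCCO[Si](C)(C)C(C)(C)C)[C@H]1[C@H](OC(=O)[C@@H](C)CC)/C=C(/C)I | intermediate
23 | (1S,2Z)-1-[(2R,3S)-2-[(1E)-2-{[(tert-butyldiphenylsilyl)oxy]methyl}-5-hydroxypent-1-en-1-yl]-4-methylidene-5-oxotetrahydrofuran-3-yl]-3-iodobut-2-en-1-yl (2S)-2-methylbutanoate | C=C1C(=O)O[C@H](/C=C(/CO[Si](c2ccccc2)(c2ccccc2)C(C)(C)C)CCCO)[C@H]1[C@H](OC(=O)[C@@H](C)CC)/C=C(/C)I | intermediate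
24 | (1S,2Z)-1-[(2R,3S)-2-[(1E)-2-{[(tert-butyldiphenylsilyl)oxy]methyl}-5-oxopent-1-en-1-yl]-4-methylidene-5-oxotetrahydrofuran-3-yl]-3-iodobut-2-en-1-yl (2S)-2-methylbutanoate | C=C1C(=O)O[C@H](/C=C(/CO[Si](c2ccccc2)(c2ccccc2)C(C)(C)C)CCC=O)[C@H]1[C@H](OC(=O)[C@@H](C)CC)/C=C(/C)I | intermediate
25 | alkenylchromium dichloride from 24 (Cr in place of I) | C=C1C(=O)O[C@H](/C=C(/CO[Si](c2ccccc2)(c2ccccc2)C(C)(C)C)CCC=O)[C@H]1[C@H](OC(=O)[C@@H](C)CC)/C=C(/C)[Cr](Cl)Cl | intermediate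
26 | (3aR,4R,5Z,7RS,10E,11aR)-10-{[(tert-butyldiphenylsilyl)oxy]methyl}-7-hydroxy-6-methyl-3-methylidene-2-oxo-2,3,3a,4,7,8,9,11a-octahydrocyclodeca[b]furan-4-yl (2S)-2-methylbutanoate (C1 epimer mixture) | C=C1C(=O)O[C@@H]2/C=C(/CO[Si](c3ccccc3)(c3ccccc3)C(C)(C)C)CCC(O)/C(C)=C\[C@@H](OC(=O)[C@@H](C)CC)[C@@H]12 | intermediate
27 | (3aR,4R,5Z,10E,11aR)-10-{[(tert-butyldiphenylsilyl)oxy]methyl}-6-methyl-3-methylidene-2,7-dioxo-2,3,3a,4,7,8,9,11a-octahydrocyclodeca[b]furan-4-yl (2S)-2-methylbutanoate | C=C1C(=O)O[C@@H]2/C=C(/CO[Si](c3ccccc3)(c3ccccc3)C(C)(C)C)CCC(=O)/C(C)=C\[C@@H](OC(=O)[C@@H](C)CC)[C@@H]12 | intermediate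
28 | (3aR,4R,5Z,7S,10E,11aR)-10-{[(tert-butyldiphenylsilyl)oxy]methyl}-7-hydroxy-6-methyl-3-methylidene-2-oxo-2,3,3a,4,7,8,9,11a-octahydrocyclodeca[b]furan-4-yl (2S)-2-methylbutanoate | C=C1C(=O)O[C@@H]2/C=C(/CO[Si](c3ccccc3)(c3ccccc3)C(C)(C)C)CC[C@H](O)/C(C)=C\[C@@H](OC(=O)[C@@H](C)CC)[C@@H]12 | intermediate
29 | (3aR,4R,5Z,7S,10E,11aR)-7-hydroxy-10-(hydroxymethyl)-6-methyl-3-methylidene-2-oxo-2,3,3a,4,7,8,9,11a-octahydrocyclodeca[b]furan-4-yl (2S)-2-methylbutanoate (CNP0526758.1) | C=C1C(=O)O[C@@H]2/C=C(/CO)CC[C@H](O)/C(C)=C\[C@@H](OC(=O)[C@@H](C)CC)[C@@H]12 | target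

**Totals**
Total step count: 17. Longest linear sequence: 15 steps (steps 1–7 and 10–17, from prop-2-yn-1-ol); steps 8–9 make the aldehyde partner.

**Three steps most likely to fail, with fallbacks**

Step 11 (Mitsunobu inversion at C8). The alcohol is hindered and C7–H is acidic, so elimination or a sluggish reaction is possible, and PPh3 can add to the α-methylene lactone. The fallback sets out from 20 and returns at 22. Alcohol 20 is sulfonylated with ClCH2SO2Cl and pyridine in CH2Cl2 at −20 °C to give the C8 chloromethanesulfonate F1. Separately, acid 21 is neutralised with Cs2CO3 to give cesium (2S)-2-methylbutanoate F2. Heating F1 with F2 and 18-crown-6 in toluene at 40–60 °C displaces the sulfonate by SN2 with inversion and gives 22, with no phosphine or azodicarboxylate present.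

Step 14 (Nozaki–Hiyama–Kishi macrocyclisation). Oligomerisation, loss of the allylic ester from the alkenyl metal, or failure of the ring to close are the risks. The fallback sets out from 14 and returns at 26, closing the ring by metathesis at C9=C10 instead. Bromide 14 is coupled with acrolein 3 under the zinc conditions of step 10 (through 19) to give the C8 vinyl carbinol F3, which has the same 7,8-anti sense as 20. Mitsunobu esterification of F3 with 21 gives the inverted ester F4. PPTS in MeOH then gives the primary alcohol F5, and Dess–Martin oxidation gives the aldehyde F6. Addition of CH2=C(CH3)MgBr in THF at −78 °C, where only the aldehyde reacts, gives the C1 isopropenyl carbinol F7 as an epimer mixture. Ring-closing metathesis of F7 with the second-generation Hoveyda–Grubbs catalyst RuCl2(H2IMes)(=CH-C6H4-2-OiPr) in toluene at 80 °C and 1 mM forms the trisubstituted C9=C10 olefin, which the ten-membered ring should hold in the Z form (not guaranteed). This gives 26, which re-enters at step 15.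

Step 16 (CBS reduction of the macrocyclic enone). The ring conformation may oppose the reagent, or the borane may touch the α-methylene lactone. The fallback sets out from 27 and returns at 28. Enone 27 is reduced under Luche conditions (NaBH4, CeCl3·7H2O, MeOH, −78 °C), where the substrate alone decides the face. Carbinol 28 is separated by chromatography from its (7R)-epimer F8, and F8 is re-oxidised with Dess–Martin periodinane to 27 and recycled.

**Further compounds**
F1 | step 11 | C8 chloromethanesulfonate of 20 (configuration of 20 retained) | C=C1C(=O)O[C@H](/C=C(/CO[Si](c2ccccc2)(c2ccccc2)C(C)(C)C)CCCO[Si](C)(C)C(C)(C)C)[C@H]1[C@@H](OS(=O)(=O)CCl)/C=C(/C)I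
F2 | step 11 | cesium (2S)-2-methylbutanoate | CC[C@H](C)C(=O)[O-].[Cs+]
F3 | step 14 | (4R,5R)-5-[(1E)-5-[(tert-butyldimethylsilyl)oxy]-2-{[(tert-butyldiphenylsilyl)oxy]methyl}pent-1-en-1-yl]-4-[(1S)-1-hydroxyprop-2-en-1-yl]-3-methylidenedihydrofuran-2(3H)-one | C=C1C(=O)O[C@H](/C=C(/CO[Si](c2ccccc2)(c2ccccc2)C(C)(C)C)CCCO[Si](C)(C)C(C)(C)C)[C@H]1[C@@H](O)C=C
F4 | step 14 | C8-inverted (2S)-2-methylbutanoate of F3 | C=C1C(=O)O[C@H](/C=C(/CO[Si](c2ccccc2)(c2ccccc2)C(C)(C)C)CCCO[Si](C)(C)C(C)(C)C)[C@H]1[C@H](OC(=O)[C@@H](C)CC)C=C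
F5 | step 14 | C1 primary alcohol from F4 | C=C1C(=O)O[C@H](/C=C(/CO[Si](c2ccccc2)(c2ccccc2)C(C)(C)C)CCCO)[C@H]1[C@H](OC(=O)[C@@H](C)CC)C=C
F6 | step 14 | C1 aldehyde from F5 | C=C1C(=O)O[C@H](/C=C(/CO[Si](c2ccccc2)(c2ccccc2)C(C)(C)C)CCC=O)[C@H]1[C@H](OC(=O)[C@@H](C)CC)C=C
F7 | step 14 | C1 isopropenyl carbinol from F6 (C1 epimer mixture) | C=C1C(=O)O[C@H](/C=C(/CO[Si](c2ccccc2)(c2ccccc2)C(C)(C)C)CCC(O)C(C)=C)[C@H]1[C@H](OC(=O)[C@@H](C)CC)C=C
F8 | step 16 | (3aR,4R,5Z,7R,10E,11aR)-epimer of 28 | C=C1C(=O)O[C@@H]2/C=C(/CO[Si](c3ccccc3)(c3ccccc3)C(C)(C)C)CC[C@@H](O)/C(C)=C\[C@@H](OC(=O)[C@@H](C)CC)[C@@H]12
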